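The readings are calculated for an exercise; the scatter is artificial.

The question was how much target the asked flask held at 8.0 h, and which of the remedies to take then.

| flask | starting material | second substrate | gas | remark | time |
|---|---|---|---|---|---|
| Wednesday's | 12 mM | 60 mM | 2.8 mM (held) | the very flask that is asked about, followed so far |  |
| Tuesday's | 18 mM | 60 mM | 2.8 mM (held) | run made earlier |  |
| flask | 12 mM | 60.0 mM | 2.8 mM (held) |  | 8.0 h |

| run | time / min | target / % | starting material / % |
|---|---|---|---|
| Wednesday's | 90.0 | 30 | 70 |
| Wednesday's | 180 | 27 | 69 |
| Wednesday's | 300 | 30 | 71 |
| Wednesday's | 360 | 29 | 71 |
| Tuesday's | 4.00 | 14 | 86 |
| Tuesday's | 8.00 | 21 | 79 |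
| Tuesday's | 12.0 | 25 | 74 |
| Tuesday's | 20.0 | 30 | 73 |

(scatter of a reading: 1.5 percentage points)

- north-west: at 8.0 h add starting material, 50.0 % of the amount charged, then wait 15 h
- south-east: change nothing and wait 15 h more
- north: at 8.0 h take out 90 % of the target then present, then wait 15 h

- removed target is counted in
- at the start none of the gas is in solution
- additions bring no volume worth counting

1. target, in percent of the starting material first charged, at 8.0 h
2. the remedy with the largest gain of target, or "none" below 2 percentage points (north-west / south-east / north / none)
3. target present, with what was taken out counted in, in percent of the starting material first charged, after south-east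
4. target present, with what was taken out counted in, in percent of the starting material first charged, after north

Wednesday's run stood flat from 90.0 min to 360 min, so I took the stop as a balance and divided the rate of making target by the rate of undoing it. At a balance that quotient is one and time drops out. With the gas held, what is left to read is the stopping ratio, target over starting material at the stop, an apparent equilibrium constant, which Wednesday's readings put at 0.413. Tuesday's run, charged with 18 mM against 12 mM, gave 0.411 at its last reading, so within the scatter the ratio did not follow the charge.

As a share, my ratio gave 29.2 % target in the asked flask, and I reckoned no gain from waiting. For adding starting material I reckoned a gain of 15 percentage points. For taking out target I reckoned a gain of 19 points, for a count of 47.8 %, so I put north ahead of north-west. One number was enough only if the stop was a balance, and the flat readings by themselves did not tell a balance from a reaction that had died.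

The forecast said 29.5 % (28.3 % to 30.7 %), a little above my share, with 29.5 % after south-east and 48 % (44 % to 51 %) after north, which it chose as best. Its ground was this: “A constant percentage with gas and second substrate effectively fixed points to a reversible step”.

    starting material + reagent ⇌ target (K = 150 /M, k = 4.90 /M/s)
    gas ⇌ reagent, rate k2*(csat - [reagent]) (kL = 0.0170 /s)
    second substrate + reagent ⇌ second product (K = 98.0 /M, k = 0.980 /M/s)

The asked flask held 29.6 % at 8.0 h, and the best remedy was north, with 48.3 % counted in against 29.6 % after south-east. Left until 4800 min, the untouched flask still held 29.6 %. The stopping ratio of 0.413 gives north a gain of 19 points, and the north flask gained 19 points. On the north-west flask the same ratio gives 15 points, and that flask gained 15 points.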